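The earlier runs and the new flask were generated by integration for substances that don't exist; noise was put on by code.

Per minute, free monomer fell in the earlier runs by a steady fraction, and I read that fraction as a count of living ends, taking the south-east run as my yardstick: it held 79.0 mM of initiator above its impurity and kept 21.8% of its free monomer after 40.0 min.

the same everywhere: impurity 31 mM

| flask | free monomer | transfer agent | initiator | remark | time |
|---|---|---|---|---|---|
| south-west | 1.5 M | 0.45 M | 14 mM | run made earlier |  |
| south-east | 1.5 M | 0.45 M | 110 mM | run made earlier |  |
| south | 0.97 M | 0.45 M | 75 mM | run made earlier |  |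
| summer | 1.5 M | 0.450 M | 25 mM |  | 50 min |
| autumn | 1.5 M | 0.450 M | 120 mM |  | 50 min |
| noon | 0.80 M | 0.450 M | 120 mM |  | 50 min |
| dusk | 0.80 M | 0.450 M | 25 mM |  | 50 min |
| midnight | 0.80 M | 0.450 M | 75 mM |  | 50 min |
| winter | 1.5 M | 0.450 M | 75 mM |  | 50 min |

| run | time / min | monomer in chains / % | free monomer / % |
|---|---|---|---|
| south-west | 3.00 | 1.0 | 97.5 |
| south-west | 6.00 | 2.1 | 99.9 |
| south-west | 15.0 | 3.7 | 94.9 |
| south-west | 40.0 | 9.8 | 88.6 |
| south-east | 4.00 | 14.3 | 86.1 |
| south-east | 12.0 | 34.3 | 60.0 |
| south-east | 25.0 | 53.4 | 37.7 |
| south-east | 40.0 | 67.9 | 21.8 |
| south | 3.00 | 7.4 | 91.5 |
| south | 6.00 | 14.9 | 87.5 |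
| south | 15.0 | 24.8 | 70.2 |
| south | 40.0 | 48.9 | 41.9 |

(readings scatter by 1 percentage point)

- a species is counted by the free monomer in it: one side product counts as two
- the analysis behind the earlier runs scatters by 1 percentage point, standard deviation
- on the list of suspects stand: free monomer + initiator -> living end + monomer in chains; free monomer + living end -> monomer in chains + living end; living end + transfer agent -> dead chain; 2 initiator -> spent initiator A; free monomer + monomer in chains -> side product; initiator + impurity -> spent initiator B

* all flasks from highest to lowest amount of monomer in chains, in percent of the free monomer charged, at 50 min (summer / autumn / noon / dusk / midnight / winter)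
* the amount of monomer in chains, in percent of the free monomer charged of the flask you put first, at 50 min
* the amount of monomer in chains, in percent of the free monomer charged of the flask you put last, at 50 min

I built dusk up one process at a time. With the main step alone, every initiator counted as a living end, the yardstick gave dusk a conversion of 45.3%.

Adding the impurity as a plain subtraction, which is the end of large charges, came out negative, since dusk's 25 mM of initiator is less than its 31 mM of impurity. Yet the south-west run, with 14 mM, did make chains: its last free monomer reading, which carries a scatter of 1 percentage point, counts 6.28 mM of living ends, a fraction 0.449 of its charge.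

So initiator is shared out in a race. At the other end, with impurity barely touched, the fraction passing is s/(s+Y), where Y is the impurity charge and s is the free monomer charge times a factor. To join the ends I let impurity decay as the living ends L form: the initiator charge equals L plus the impurity consumed, which is Y times one minus exp(−L/s). Solved on the south-west run, this gave 0.0146 as the selectivity factor, the amount of impurity that matches a unit amount of free monomer in the race for initiator.

For dusk s came to 11.7 mM, so the low-end value was 6.84 mM of living ends; one Newton step on the balance made it 8.63 mM, a fraction 0.345 of dusk's charge, and the yardstick turned this into a conversion of 18.8%. For summer, with s at 21.9 mM and a start of 10.4 mM, the same steps gave 11.9 mM and a conversion of 25.0%, more than dusk's.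

Side product, my last addition, takes monomer out of chains: the south-east run's last readings fall 10 points short of the charge, so I expected dusk's monomer in chains to lie under its conversion.

The forecast, made from the same runs, ran noon > autumn > midnight > winter > dusk > summer, with 79% first and 21% last, and said of its rate constants: “The dependence is convex, consistent with partial loss of initiator to impurity”. It set dusk above summer, where my conversions stood the other way.

The flask gave noon > autumn > midnight > winter > summer > dusk, with 77.8% of monomer in chains first and 15.4% last.

    free monomer + initiator → living end + monomer in chains (k = 0.00935 M⁻¹ s⁻¹)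
    free monomer + living end → monomer in chains + living end, rate k2*[living end]*[free monomer] (k = 0.00802 M⁻¹ s⁻¹)
    living end + transfer agent → dead chain (kL = 1.18 × 10⁻⁴ M⁻¹ s⁻¹)
    2 initiator → spent initiator A (k = 0.00583 M⁻¹ s⁻¹)
    free monomer + monomer in chains → side product (k = 1.05 × 10⁻⁴ M⁻¹ s⁻¹)
    initiator + impurity → spent initiator B (k = 0.687 M⁻¹ s⁻¹)

Dusk stayed low because its initiator was used up, 0% of the charge remaining at 50.0 min: the same flask with initiator kept from running down gives 92.4% of monomer in chains against 15.4%. By the selectivity factor 16.4 mM of that charge went to the impurity, and dusk held 16.6 mM of spent initiator B. For the neighbour of dusk with 10.0 mM of initiator, the factor starts from 2.74 mM, reaches 2.99 mM of living ends, and the yardstick leaves 93.0% of the free monomer; that neighbour held 92.9% at 50.0 min.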